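**Assumption (one line):** labdane numbering is used (decalin C1–C10, side chain C11–C16 on C9, C17 on C8, C20 on C10; "tetranor" = C13–C16 absent); the target is read as (13S)-labd-7-ene-15,17-diyl diacetate of the normal (5S,9R,10S) series, so (+)-sclareolide supplies the decalin.

## Retrosynthetic overview

1. Target 25 ⇐ Barton–McCombie removal of the C12 hydroxyl of 23; the C15 acetate ⇐ hydroboration of the C14=C15 vinyl group of 20.
2. Key C12–C13 bond ⇐ syn-selective asymmetric crotylboration (carbonyl allylation) of C12 aldehyde 14 with the (Z)-crotylborane made from cis-2-butene 15; this sets C13.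
3. The C7=C8–C17H2OAc unit of 14 ⇐ nor-ketone 7 by kinetic enol triflate, Pd methoxycarbonylation, DIBAL-H and acetylation.
4. Ketone 7 ⇐ lactone reduction, dehydration and ozonolysis of (+)-sclareolide 1.
5. No ring is formed: the trans-decalin with C5, C9 and C10 is taken intact from 1, and only its lactone ring is opened (step 1).

## Route

Step 1
Reactants: 1 (+)-sclareolide
Product: 2 13,14,15,16-tetranorlabdane-8α,12-diol
Conditions: LiAlH4, THF, 0 °C → rt; H2O/NaOH work-up
Reagents that add atoms: none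
Why: Hydride reduction of the γ-lactone gives the 8,12-diol without touching C5, C8, C9 or C10, which come from the chiral pool.

Step 2
Reactants: 2 13,14,15,16-tetranorlabdane-8α,12-diol
Product: 3 12-(tert-butyldimethylsilyloxy)-13,14,15,16-tetranorlabdan-8α-ol
Conditions: TBSCl, imidazole, CH2Cl2, rt
Reagents that add atoms: tert-butyldimethylsilyl chloride CC(C)(C)[Si](C)(C)Cl
Why: Silyl ether formation is selective for the primary hydroxyl over the hindered tertiary C8 hydroxyl.

Step 3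
Reactants: 3 12-(tert-butyldimethylsilyloxy)-13,14,15,16-tetranorlabdan-8α-ol
Product: 5 12-(tert-butyldimethylsilyloxy)-13,14,15,16-tetranorlabd-8(17)-ene, via chlorosulfite ester 4 (not isolated)
Conditions: SOCl2, pyridine, CH2Cl2, −78 °C
Reagents that add atoms: none
Why: E2 dehydration through the chlorosulfite; the equatorial 8α leaving group has no anti-periplanar ring hydrogen, so a C17 methyl hydrogen is removed and the exocyclic olefin should be the major isomer (minor endocyclic isomers are carried on and removed after step 4).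

Step 4
Reactants: 5 12-(tert-butyldimethylsilyloxy)-13,14,15,16-tetranorlabd-8(17)-ene
Product: 7 12-(tert-butyldimethylsilyloxy)-13,14,15,16,17-pentanorlabdan-8-one, via secondary ozonide 6 (not isolated)
Conditions: O3, CH2Cl2, −78 °C; Me2S, −78 °C → rt
Reagents that add atoms: ozone [O-][O+]=O
Why: Ozonolysis (Criegee) cleaves C8=C17 to the ketone, which is easily separated from the ring-opened dicarbonyls of the endocyclic isomers; C9, now α to the ketone, keeps its thermodynamically favoured equatorial (β) side chain.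

Step 5
Reactants: 7 12-(tert-butyldimethylsilyloxy)-13,14,15,16,17-pentanorlabdan-8-one
Product: 9 12-(tert-butyldimethylsilyloxy)-13,14,15,16,17-pentanorlabd-7-en-8-yl trifluoromethanesulfonate, via lithium Δ7-enolate 8 (not isolated)
Conditions: LDA, THF, −78 °C; PhNTf2, −78 → 0 °C
Reagents that add atoms: N-phenylbis(trifluoromethanesulfonimide) O=S(=O)(N(c1ccccc1)S(=O)(=O)C(F)(F)F)C(F)(F)F
Why: Kinetic enolate formation takes the C7 methylene proton (the C9 methine is shielded by quaternary C10 and the side chain), and O-triflation fixes the double bond at C7=C8 without epimerising C9.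

Step 6
Reactants: 9 12-(tert-butyldimethylsilyloxy)-13,14,15,16,17-pentanorlabd-7-en-8-yl trifluoromethanesulfonate
Product: 10 methyl 12-(tert-butyldimethylsilyloxy)-13,14,15,16-tetranorlabd-7-en-17-oate
Conditions: Pd(OAc)2 (5 mol%), dppf, Et3N, CO (1 atm), MeOH/DMF, 60 °C
Reagents that add atoms: carbon monoxide [C-]#[O+]; methanol CO
Why: Pd-catalysed alkoxycarbonylation of the vinyl triflate installs C17 regiospecifically on C8 with the alkene held at C7=C8.

Step 7
Reactants: 10 methyl 12-(tert-butyldimethylsilyloxy)-13,14,15,16-tetranorlabd-7-en-17-oate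
Product: 11 12-(tert-butyldimethylsilyloxy)-13,14,15,16-tetranorlabd-7-en-17-ol
Conditions: DIBAL-H (2.5 equiv), CH2Cl2, −78 → 0 °C; Rochelle salt
Reagents that add atoms: none
Why: DIBAL-H 1,2-reduction of the enoate gives the allylic alcohol without conjugate reduction.

Step 8
Reactants: 11 12-(tert-butyldimethylsilyloxy)-13,14,15,16-tetranorlabd-7-en-17-ol
Product: 12 12-(tert-butyldimethylsilyloxy)-13,14,15,16-tetranorlabd-7-en-17-yl acetate
Conditions: Ac2O, pyridine, DMAP (cat.), CH2Cl2, rt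
Reagents that add atoms: acetic anhydride CC(=O)OC(C)=O
Why: DMAP-catalysed acetylation installs the C17 acetate of the target early, so the C17 alcohol can never lactonise or compete later.

Step 9
Reactants: 12 12-(tert-butyldimethylsilyloxy)-13,14,15,16-tetranorlabd-7-en-17-yl acetate
Product: 13 12-hydroxy-13,14,15,16-tetranorlabd-7-en-17-yl acetate
Conditions: HF·pyridine, pyridine, THF, 0 °C → rt
Reagents that add atoms: none
Why: Buffered fluoride desilylation frees the primary alcohol and leaves the allylic acetate intact.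

Step 10
Reactants: 13 12-hydroxy-13,14,15,16-tetranorlabd-7-en-17-yl acetate
Product: 14 12-oxo-13,14,15,16-tetranorlabd-7-en-17-yl acetate
Conditions: Dess–Martin periodinane, CH2Cl2, rt
Reagents that add atoms: none
Why: Dess–Martin oxidation gives the aldehyde under near-neutral conditions; it has no α-stereocentre to lose.

Step 11
Reactants: 14 12-oxo-13,14,15,16-tetranorlabd-7-en-17-yl acetate; 15 cis-2-butene
Product: 20 (12R,13R)-12-hydroxylabda-7,14-dien-17-yl acetate, via (Z)-crotylpotassium 16 (not isolated), via methoxyborate ate complex 17 (not isolated), via (Z)-crotyl-B(Ipc)2 18 (not isolated), via O-B(Ipc)2 borinate 19 (not isolated)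
Conditions: 15, KOtBu, n-BuLi, THF, −78 → −45 °C; (−)-Ipc2BOMe [from (+)-α-pinene], −78 °C; BF3·OEt2, −78 °C; then 14, −78 °C, 4 h; NaBO3·4H2O, THF/H2O, rt
Reagents that add atoms: none
Why: Brown asymmetric crotylboration (carbonyl allylation) through a chair Zimmerman–Traxler transition state: the (Z)-crotyl group gives the syn adduct and the (+)-α-pinene-derived Ipc2B unit attacks the Si face of the aldehyde, so C12 and C13 are set as (12R,13R); this C13 arrangement is that of the target (13S once C12 is deoxygenated).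

Step 12
Reactants: 20 (12R,13R)-12-hydroxylabda-7,14-dien-17-yl acetate
Product: 22 (12R,13R)-12,15-dihydroxylabd-7-en-17-yl acetate, via bis(9-BBN) adduct 21 (not isolated)
Conditions: 9-BBN (3 equiv), THF, 0 °C → rt; NaBO3·4H2O, H2O, rt
Reagents that add atoms: sodium perborate (anion drawn as the dimer) [Na+].[Na+].O[B-]1(O)OO[B-](O)(O)OO1
Why: Anti-Markovnikov hydroboration–oxidation with 9-BBN takes the monosubstituted vinyl group and not the trisubstituted ring alkene, and perborate oxidation spares the acetate; C13 is not touched.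

Step 13
Reactants: 22 (12R,13R)-12,15-dihydroxylabd-7-en-17-yl acetate
Product: 23 (12R,13R)-12-hydroxylabd-7-ene-15,17-diyl diacetate
Conditions: AcCl (1.05 equiv), 2,4,6-collidine, CH2Cl2, −78 °C
Reagents that add atoms: acetyl chloride CC(=O)Cl
Why: Selective acylation of the primary C15 hydroxyl; the secondary C12 hydroxyl is flanked by the C13 branch and the decalin and reacts much more slowly.

Step 14
Reactants: 23 (12R,13R)-12-hydroxylabd-7-ene-15,17-diyl diacetate
Product: 24 (12R,13R)-12-[(1H-imidazol-1-ylcarbonothioyl)oxy]labd-7-ene-15,17-diyl diacetate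
Conditions: 1,1'-thiocarbonyldiimidazole, DMAP (cat.), toluene, 80 °C
Reagents that add atoms: 1,1'-thiocarbonyldiimidazole S=C(n1ccnc1)n1ccnc1
Why: Thiocarbonyl activation for the Barton–McCombie reaction under neutral conditions, so no alkoxide is formed that could trigger acetyl migration.

Step 15
Reactants: 24 (12R,13R)-12-[(1H-imidazol-1-ylcarbonothioyl)oxy]labd-7-ene-15,17-diyl diacetate
Product: 25 (13S)-labd-7-ene-15,17-diyl diacetate
Conditions: Bu3SnH, AIBN (cat.), toluene, 110 °C
Reagents that add atoms: none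
Why: Barton–McCombie radical deoxygenation removes the temporary C12 stereocentre; the secondary C12 radical is reduced by tin hydride faster than any 4-exo/5-endo closure onto C7=C8, the acetates are inert, and C13 keeps its configuration (its descriptor changes from R to S only through CIP priorities).

## Compound list

1 | (+)-sclareolide, (3aR,5aS,9aS,9bR)-3a,6,6,9a-tetramethyldecahydronaphtho[2,1-b]furan-2(1H)-one | O=C1C[C@H]2[C@](C)(O1)CC[C@H]3C(C)(C)CCC[C@]23C | starting material
2 | 13,14,15,16-tetranorlabdane-8α,12-diol, (1R,2R,4aS,8aS)-1-(2-hydroxyethyl)-2,5,5,8a-tetramethyldecahydronaphthalen-2-ol | OCC[C@H]1[C@](C)(O)CC[C@H]2C(C)(C)CCC[C@]12C | intermediate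
3 | 12-(tert-butyldimethylsilyloxy)-13,14,15,16-tetranorlabdan-8α-ol | CC(C)(C)[Si](C)(C)OCC[C@H]1[C@](C)(O)CC[C@H]2C(C)(C)CCC[C@]12C | intermediate
4 | 8α-chlorosulfite ester of 3 | CC(C)(C)[Si](C)(C)OCC[C@H]1[C@](C)(OS(=O)Cl)CC[C@H]2C(C)(C)CCC[C@]12C | intermediate (not isolated)
5 | 12-(tert-butyldimethylsilyloxy)-13,14,15,16-tetranorlabd-8(17)-ene | CC(C)(C)[Si](C)(C)OCC[C@H]1C(=C)CC[C@H]2C(C)(C)CCC[C@]12C | intermediate
6 | secondary ozonide of 5 (spiro-1,2,4-trioxolane at C8) | CC(C)(C)[Si](C)(C)OCC[C@H]1C3(OCOO3)CC[C@H]2C(C)(C)CCC[C@]12C | intermediate (not isolated)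
7 | 12-(tert-butyldimethylsilyloxy)-13,14,15,16,17-pentanorlabdan-8-one (9α-H) | CC(C)(C)[Si](C)(C)OCC[C@H]1C(=O)CC[C@H]2C(C)(C)CCC[C@]12C | intermediate
8 | lithium Δ7-enolate of 7 | CC(C)(C)[Si](C)(C)OCC[C@H]1C(O[Li])=CC[C@H]2C(C)(C)CCC[C@]12C | intermediate (not isolated)
9 | 12-(tert-butyldimethylsilyloxy)-13,14,15,16,17-pentanorlabd-7-en-8-yl trifluoromethanesulfonate | CC(C)(C)[Si](C)(C)OCC[C@H]1C(OS(=O)(=O)C(F)(F)F)=CC[C@H]2C(C)(C)CCC[C@]12C | intermediate
10 | methyl 12-(tert-butyldimethylsilyloxy)-13,14,15,16-tetranorlabd-7-en-17-oate | CC(C)(C)[Si](C)(C)OCC[C@H]1C(C(=O)OC)=CC[C@H]2C(C)(C)CCC[C@]12C | intermediate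
11 | 12-(tert-butyldimethylsilyloxy)-13,14,15,16-tetranorlabd-7-en-17-ol | CC(C)(C)[Si](C)(C)OCC[C@H]1C(CO)=CC[C@H]2C(C)(C)CCC[C@]12C | intermediate
12 | 12-(tert-butyldimethylsilyloxy)-13,14,15,16-tetranorlabd-7-en-17-yl acetate | CC(C)(C)[Si](C)(C)OCC[C@H]1C(COC(C)=O)=CC[C@H]2C(C)(C)CCC[C@]12C | intermediate
13 | 12-hydroxy-13,14,15,16-tetranorlabd-7-en-17-yl acetate | OCC[C@H]1C(COC(C)=O)=CC[C@H]2C(C)(C)CCC[C@]12C | intermediate
14 | 12-oxo-13,14,15,16-tetranorlabd-7-en-17-yl acetate | O=CC[C@H]1C(COC(C)=O)=CC[C@H]2C(C)(C)CCC[C@]12C | intermediate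
15 | cis-2-butene | C/C=C\C | starting material
16 | (Z)-crotylpotassium | [K+].C/C=C\[CH2-] | intermediate (not isolated)
17 | potassium (Z)-but-2-enyl(methoxy)bis(isopinocampheyl)borate | [K+].C/C=C\C[B-](OC)([C@@H]1C[C@@H]2C[C@H]([C@H]1C)C2(C)C)[C@@H]1C[C@@H]2C[C@H]([C@H]1C)C2(C)C | intermediate (not isolated)
18 | (Z)-but-2-enylbis(isopinocampheyl)borane, Ipc from (+)-α-pinene | C/C=C\CB([C@@H]1C[C@@H]2C[C@H]([C@H]1C)C2(C)C)[C@@H]1C[C@@H]2C[C@H]([C@H]1C)C2(C)C | intermediate (not isolated)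
19 | 12-O-[bis(isopinocampheyl)boryl] borinate of 20 | C=C[C@@H](C)[C@H](OB([C@@H]1C[C@@H]2C[C@H]([C@H]1C)C2(C)C)[C@@H]1C[C@@H]2C[C@H]([C@H]1C)C2(C)C)C[C@H]1C(COC(C)=O)=CC[C@H]2C(C)(C)CCC[C@]12C | intermediate (not isolated)
20 | (12R,13R)-12-hydroxylabda-7,14-dien-17-yl acetate | C=C[C@@H](C)[C@H](O)C[C@H]1C(COC(C)=O)=CC[C@H]2C(C)(C)CCC[C@]12C | intermediate
21 | 15-(9-borabicyclo[3.3.1]non-9-yl) 12-O-(9-borabicyclo[3.3.1]non-9-yl) adduct of 20 | C(C[C@@H](C)[C@H](OB1C2CCCC1CCC2)C[C@H]1C(COC(C)=O)=CC[C@H]2C(C)(C)CCC[C@]12C)B1C2CCCC1CCC2 | intermediate (not isolated)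
22 | (12R,13R)-12,15-dihydroxylabd-7-en-17-yl acetate | OCC[C@@H](C)[C@H](O)C[C@H]1C(COC(C)=O)=CC[C@H]2C(C)(C)CCC[C@]12C | intermediate
23 | (12R,13R)-12-hydroxylabd-7-ene-15,17-diyl diacetate | CC(=O)OCC[C@@H](C)[C@H](O)C[C@H]1C(COC(C)=O)=CC[C@H]2C(C)(C)CCC[C@]12C | intermediate
24 | (12R,13R)-12-[(1H-imidazol-1-ylcarbonothioyl)oxy]labd-7-ene-15,17-diyl diacetate | CC(=O)OCC[C@@H](C)[C@H](OC(=S)n1ccnc1)C[C@H]1C(COC(C)=O)=CC[C@H]2C(C)(C)CCC[C@]12C | intermediate
25 | (13S)-labd-7-ene-15,17-diyl diacetate, (3S)-5-[(1R,4aS,8aS)-2-(acetoxymethyl)-5,5,8a-trimethyl-1,4,4a,5,6,7,8,8a-octahydronaphthalen-1-yl]-3-methylpentyl acetate | CC(=O)OCC[C@@H](C)CC[C@H]1C(COC(C)=O)=CC[C@H]2C(C)(C)CCC[C@]12C | target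

## Summary

Total step count: 15. Longest linear sequence: 15 steps (1 → 25); cis-2-butene 15 enters in step 11.

Three steps most likely to fail, each with a fallback:

**Step 3 (regiochemistry of the dehydration).** The fallback sets out from 3 and comes back at 11. If the endocyclic olefin dominates, it becomes the productive isomer. Chlorosulfite 4 is allowed to eliminate at higher temperature, and the trisubstituted olefin 12-(tert-butyldimethylsilyloxy)-13,14,15,16-tetranorlabd-7-ene F1 is purified on AgNO3-silica. Its C17 methyl, the CH3 on the more substituted alkene carbon, is then oxidised directly by catalytic SeO2/t-BuOOH in CH2Cl2, with NaBH4 to return any over-oxidised enal. This gives allylic alcohol 11 and replaces the ozonolysis–triflation–carbonylation–reduction sequence by one C–H oxidation.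

**Step 6 (carbonylation of the hindered vinyl triflate).** The fallback sets out from 5 and comes back at 11. The exocyclic olefin is epoxidised from the less hindered α-face (mCPBA, NaHCO3, CH2Cl2, 0 °C) to 12-(tert-butyldimethylsilyloxy)-8α,17-epoxy-13,14,15,16-tetranorlabdane F2. The epoxide is then isomerised with diethylaluminium 2,2,6,6-tetramethylpiperidide in toluene at 0 °C; the bulky amide removes a C7 hydrogen and opens the epoxide to the Δ7-17-ol 11, so no palladium chemistry is needed.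

**Step 11 (stereocontrol and handling of the crotylborane).** The fallback sets out from 14 and comes back at 20, and replaces the allylation by an auxiliary-controlled aldol.
- Evans syn-aldol of 14 with (S)-4-benzyl-3-propionyloxazolidin-2-one (Bu2BOTf, i-Pr2NEt, CH2Cl2, −78 → 0 °C; pH 7 buffer/H2O2) gives the (2S,3R)-syn imide, 12-hydroxy-14-[(S)-4-benzyl-2-oxooxazolidin-3-yl]-14-oxo-15-norlabd-7-en-17-yl acetate F3. It has the same spatial arrangement at C12 and C13 as 20.
- Me3Al/MeNHOMe·HCl (THF, −20 → 0 °C) gives the Weinreb amide, 12-hydroxy-14-[methoxy(methyl)amino]-14-oxo-15-norlabd-7-en-17-yl acetate F4.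
- TESCl/imidazole gives its 12-O-triethylsilyl ether F5.
- Cp2Zr(H)Cl (THF, rt), which tolerates the acetate, gives the aldehyde, 14-oxo-12-(triethylsilyloxy)-15-norlabd-7-en-17-yl acetate F6.
- Wittig methylenation (Ph3P=CH2, THF, −78 → 0 °C) gives 12-(triethylsilyloxy)labda-7,14-dien-17-yl acetate F7.
- HF·pyridine returns 20.

## Further compounds

F1 | step 3 | 12-(tert-butyldimethylsilyloxy)-13,14,15,16-tetranorlabd-7-ene | CC(C)(C)[Si](C)(C)OCC[C@H]1C(C)=CC[C@H]2C(C)(C)CCC[C@]12C
F2 | step 6 | 12-(tert-butyldimethylsilyloxy)-8α,17-epoxy-13,14,15,16-tetranorlabdane | CC(C)(C)[Si](C)(C)OCC[C@H]1[C@@]3(CO3)CC[C@H]2C(C)(C)CCC[C@]12C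
F3 | step 11 | (12R,13S)-12-hydroxy-14-[(S)-4-benzyl-2-oxooxazolidin-3-yl]-14-oxo-15-norlabd-7-en-17-yl acetate (Evans syn-aldol imide) | O=C(N1[C@@H](Cc2ccccc2)COC1=O)[C@@H](C)[C@H](O)C[C@H]1C(COC(C)=O)=CC[C@H]2C(C)(C)CCC[C@]12C
F4 | step 11 | (12R,13S)-12-hydroxy-14-[methoxy(methyl)amino]-14-oxo-15-norlabd-7-en-17-yl acetate (Weinreb amide) | CON(C)C(=O)[C@@H](C)[C@H](O)C[C@H]1C(COC(C)=O)=CC[C@H]2C(C)(C)CCC[C@]12C
F5 | step 11 | 12-O-triethylsilyl ether of F4 | CON(C)C(=O)[C@@H](C)[C@H](O[Si](CC)(CC)CC)C[C@H]1C(COC(C)=O)=CC[C@H]2C(C)(C)CCC[C@]12C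
F6 | step 11 | 14-oxo-12-(triethylsilyloxy)-15-norlabd-7-en-17-yl acetate | O=C[C@@H](C)[C@H](O[Si](CC)(CC)CC)C[C@H]1C(COC(C)=O)=CC[C@H]2C(C)(C)CCC[C@]12C
F7 | step 11 | (12R,13R)-12-(triethylsilyloxy)labda-7,14-dien-17-yl acetate | C=C[C@@H](C)[C@H](O[Si](CC)(CC)CC)C[C@H]1C(COC(C)=O)=CC[C@H]2C(C)(C)CCC[C@]12C
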